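Thursday's flask, the nearest to elm, holds 34% of its G at 1.25 d and 5% at 6.00 d. Read as one pseudo-first-order decay, these two readings give 0.404 d⁻¹; this is the tail constant k, the fractional loss of G per day after the first rush.

| flask | G | J | Q | D | remark | time |
|---|---|---|---|---|---|---|
| Thursday's | 0.050 M | 1.2 equiv | 1.9 equiv | 0.30 equiv | run made earlier |  |
| Sunday's | 0.050 M | 1.2 equiv | 3 equiv | 0.30 equiv | run made earlier |  |
| Wednesday's | 0.050 M | 1.2 equiv | 4.5 equiv | 0.30 equiv | run made earlier |  |
| elm | 0.050 M | 1.20 equiv | 2.00 equiv | 0.300 equiv |  | 10 d |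
| alder | 0.050 M | 1.20 equiv | 4.00 equiv | 0.300 equiv |  | 10 d |

| run | time / d | G / % | E / % |
|---|---|---|---|
| Thursday's | 1.25 | 34 | 56 |
| Thursday's | 3.00 | 17 | 61 |
| Thursday's | 4.00 | 12 | 61 |
| Thursday's | 6.00 | 5 | 64 |
| Thursday's | 8.00 | 5 | 64 |
| Sunday's | 0.625 | 45 | 51 |
| Sunday's | 1.67 | 25 | 60 |
| Sunday's | 3.00 | 13 | 64 |
| Sunday's | 5.00 | 4 | 67 |
| Sunday's | 8.00 | 0 | 66 |
| Wednesday's | 0.625 | 41 | 48 |
| Wednesday's | 1.04 | 32 | 55 |
| Wednesday's | 2.08 | 20 | 65 |
| Wednesday's | 4.00 | 8 | 68 |
| Wednesday's | 8.00 | 0 | 72 |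

(each reading ± 1.5 percentage points)

- a species is counted by the G in it: one GE counts as two
- amounts and yields of X count Z too
- what was read earlier has a scatter of 1.5 percentage points, one standard deviation
- on the list of suspects stand: G + J -> X + E; J + X <-> JX; X + Q <-> Z; X + D -> XD; G + E -> GE; X + Q <-> XQ

1. part of the G that has reacted at the end, elm
2. part of the G that has reacted at the end, alder
3. what raising the equivalents of Q from its lowest to its highest value here does to the part of the G that has reacted (changes below 5 percentage points count as none) (it rises / no change / it falls)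

Thursday's reading at 8.00 d repeats 5%, but the scatter is 1.5 percentage points, and Sunday's and Wednesday's flasks read 0% and 0% of G at that time, so the reckoning here takes the decay to go on. Carried from 1.25 d to 10 d, k gives elm a reckoned 0.995% of its G, so by this reckoning 99.0% has reacted. Wednesday's flask, read the same way from 0.625 d to 4.00 d, gives 0.484 d⁻¹; taken over to alder, with 4.00 equiv of Q against 4.5 equiv, this gives from 8% a reckoned 0.438% of G. The two reckoned figures differ by 0.56 points, under the margin of 5 points.

The forecast, reading “a tail of roughly first-order decay”, gives 97% for elm, lower than this reckoning, 99.5% for alder, and no change.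

The flasks give 98.6% for elm and 99.4% for alder, a change of 0.82 points: no change.

    G + J → X + E (k = 0.0400 L mol⁻¹ min⁻¹)
    J + X ⇌ JX, settled at all times (K = 41000 L mol⁻¹)
    X + Q ⇌ Z, settled at all times (K = 170 L mol⁻¹)
    X + D → XD (k = 0.200 L mol⁻¹ min⁻¹)
    G + E → GE (k = 0.00310 L mol⁻¹ min⁻¹)
    X + Q ⇌ XQ (K = 2300 L mol⁻¹, k = 0.450 L mol⁻¹ min⁻¹)

In elm, between 5.00 d and 10.0 d, G falls from 8.18% to 1.42%, a tail constant of 0.350 d⁻¹, while free J stands at 6.13% and then 5.98% of its charge. The neighbour is elm with 0.020 M of G, equivalents held. Taking k in proportion to the G charged, as for the two-body steps G + J and G + E, its 10 d counts as 4.00 d on Thursday's clock, and Thursday's k of 0.404 d⁻¹ gives a reckoned 11.2% of G. The neighbour ends with 9.7% of its G.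

The runs were generated by integration on assumed constants; noise was put on by code.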